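## Retrosynthetic overview

- Target: a germacra-1(10),4,11(13)-trien-12,8-olide with a free 3-OH and isovalerates on O6 and O15. No ring exists until the last step.
- Last step: the ten-membered carbocycle closes first (C7–C8, intramolecular allylboration of a C8 aldehyde by a C13 allylboronate), and the boron alkoxide then closes the α-methylene lactone onto the C12 methyl ester in the same flask.
- The open chain is cut at C3–C4: Ni/Cr coupling of a C8–C3 aldehyde with a C4 vinyl iodide that already carries both isovalerates and the allylboronate.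
- Vinyl iodide piece: 2-butyne-1,4-diol → ynal → asymmetric addition of methyl propiolate (sets C6) → ynoate to allylboronate (hydroalumination/ICH2Bpin) → hydrostannation/iodination.
- Aldehyde piece: Negishi carboalumination of a silyl butynyl ether, ethylene oxide, oxidation.

Numbering: atom labels (C1–C15) follow germacrane numbering of the target: C7/C8 ring fusion, C6 acyloxy carbon, C3 carbinol, C4=C5 and C1=C10 alkenes, C15 acyloxymethyl, C11–C13 methylene-lactone carbons.

Assumption: the ligand enantiomers named in steps 5 and 9 are taken to give the configurations drawn; if either gives the antipodal carbinol, its mirror-image ligand is used.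

## Route

Step 1
Reactants: 1 tert-butyl(but-3-yn-1-yloxy)dimethylsilane
Product: 4 (E)-6-[(tert-butyldimethylsilyl)oxy]-4-methylhex-3-en-1-ol, via alkenyldimethylalane 2 (not isolated), via lithium alkenylalanate 3 (not isolated)
Conditions: Me3Al, Cp2ZrCl2 (cat.), CH2Cl2, 0 °C to rt; n-BuLi, THF–hexane, −78 °C; ethylene oxide, −78 °C to rt; aqueous work-up
Reagents that add atoms: trimethylaluminium C[Al](C)C; ethylene oxide C1CO1
Why: Zirconium-catalysed Negishi carboalumination adds methyl and aluminium cis across the terminal alkyne (methyl to the internal carbon), and the derived alanate opens ethylene oxide with retention, which fixes the (E)-trisubstituted C1=C10 alkene.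

Step 2
Reactants: 4 (E)-6-[(tert-butyldimethylsilyl)oxy]-4-methylhex-3-en-1-ol
Product: 5 (E)-6-[(tert-butyldimethylsilyl)oxy]-4-methylhex-3-enal
Conditions: Dess–Martin periodinane, CH2Cl2, 0 °C to rt; used crude
Reagents that add atoms: none
Why: Dess–Martin oxidation of the homoallylic primary alcohol gives the β,γ-unsaturated aldehyde under non-basic conditions that do not move the alkene into conjugation.

Step 3
Reactants: 6 but-2-yne-1,4-diol
Product: 7 4-hydroxybut-2-yn-1-yl 3-methylbutanoate
Conditions: diol (4 equiv), isovaleryl chloride (1 equiv), pyridine, THF, 0 °C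
Reagents that add atoms: isovaleryl chloride CC(C)CC(Cl)=O
Why: Statistical monoacylation (nucleophilic acyl substitution) of the cheap symmetrical diol used in excess gives the mono-ester, and the surplus diol is removed by aqueous extraction.

Step 4
Reactants: 7 4-hydroxybut-2-yn-1-yl 3-methylbutanoate
Product: 8 4-oxobut-2-yn-1-yl 3-methylbutanoate
Conditions: Dess–Martin periodinane, CH2Cl2, 0 °C; used crude
Reagents that add atoms: none
Why: Dess–Martin oxidation converts the propargylic alcohol into the ynal without touching the ester.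

Step 5
Reactants: 8 4-oxobut-2-yn-1-yl 3-methylbutanoate; 9 methyl propiolate
Product: 11 methyl (R)-4-hydroxy-7-[(3-methylbutanoyl)oxy]hepta-2,5-diynoate, via methylzinc acetylide 10 (not isolated)
Conditions: Me2Zn (3 equiv), (S,S)-ProPhenol (20 mol%), Ph3P=O (40 mol%), toluene, 0 °C
Reagents that add atoms: none
Why: Trost's dinuclear zinc–ProPhenol asymmetric alkynylation adds the zinc acetylide of methyl propiolate to one face of the aldehyde, so the C6 carbinol centre (R) is set by catalyst control.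

Step 6
Reactants: 11 methyl (R)-4-hydroxy-7-[(3-methylbutanoyl)oxy]hepta-2,5-diynoate
Product: 12 methyl (R)-4,7-bis[(3-methylbutanoyl)oxy]hepta-2,5-diynoate
Conditions: isovaleryl chloride, pyridine, CH2Cl2, −20 °C
Reagents that add atoms: isovaleryl chloride CC(C)CC(Cl)=O
Why: Cold acylation with the acid chloride and a weak base esterifies the secondary alcohol with retention at C6 before the base-sensitive γ-oxy ynoate can isomerise.

Step 7
Reactants: 12 methyl (R)-4,7-bis[(3-methylbutanoyl)oxy]hepta-2,5-diynoate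
Product: 14 methyl (2Z,4S)-4,7-bis[(3-methylbutanoyl)oxy]-2-[(4,4,5,5-tetramethyl-1,3,2-dioxaborolan-2-yl)methyl]hept-2-en-5-ynoate, via alpha-aluminated enoate 13 (not isolated)
Conditions: i-Bu2AlH, HMPA, THF, 0 °C; then ICH2Bpin, 0 °C to rt
Reagents that add atoms: 2-(iodomethyl)-4,4,5,5-tetramethyl-1,3,2-dioxaborolane CC1(C)OB(CI)OC1(C)C
Why: Conjugate cis-hydroalumination of the ynoate by the i-Bu2AlH·HMPA complex (Tsuda) and C-alkylation of the α-aluminated enoate with the iodomethylboronate (Hall-type allylboronate synthesis) install C13 with C6 trans to CH2B, while the HMPA-attenuated hydride leaves the isolated esters and the second alkyne alone.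

Step 8
Reactants: 14 methyl (2Z,4S)-4,7-bis[(3-methylbutanoyl)oxy]-2-[(4,4,5,5-tetramethyl-1,3,2-dioxaborolan-2-yl)methyl]hept-2-en-5-ynoate
Product: 16 methyl (2Z,4S,5E)-6-iodo-4,7-bis[(3-methylbutanoyl)oxy]-2-[(4,4,5,5-tetramethyl-1,3,2-dioxaborolan-2-yl)methyl]hepta-2,5-dienoate, via alkenylstannane 15 (not isolated)
Conditions: Bu3SnH, PdCl2(PPh3)2 (3 mol%), THF, 0 °C; then I2, CH2Cl2, 0 °C
Reagents that add atoms: iodine II
Why: Palladium-catalysed cis-hydrostannation places tin on the less hindered alkyne carbon (C4, next to CH2O and away from the branched C6), and iododestannylation with retention gives the vinyl iodide in which C15 and C6 are cis.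

Step 9
Reactants: 5 (E)-6-[(tert-butyldimethylsilyl)oxy]-4-methylhex-3-enal; 16 methyl (2Z,4S,5E)-6-iodo-4,7-bis[(3-methylbutanoyl)oxy]-2-[(4,4,5,5-tetramethyl-1,3,2-dioxaborolan-2-yl)methyl]hepta-2,5-dienoate
Product: 18 methyl (2Z,4R,5E,7R,9E)-12-[(tert-butyldimethylsilyl)oxy]-7-hydroxy-10-methyl-4-[(3-methylbutanoyl)oxy]-6-{[(3-methylbutanoyl)oxy]methyl}-2-[(4,4,5,5-tetramethyl-1,3,2-dioxaborolan-2-yl)methyl]dodeca-2,5,9-trienoate, via alkenylchromium dichloride 17 (not isolated)
Conditions: CrCl2 (4 equiv), NiCl2 (2 mol%), (S)-4-isopropyl-oxazoline methanesulfonamide ligand (Kishi type), Et3N, THF, rt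
Reagents that add atoms: none
Why: In this asymmetric Nozaki–Hiyama–Kishi coupling the nickel-catalysed alkenylchromium reagent adds 1,2 to the aldehyde with retention of alkene geometry, and the chiral sulfonamide ligand on chromium selects the aldehyde face to set C3 (R) by reagent control, the electron-poor allylboronate being too slow to compete at rt.

Step 10
Reactants: 18 methyl (2Z,4R,5E,7R,9E)-12-[(tert-butyldimethylsilyl)oxy]-7-hydroxy-10-methyl-4-[(3-methylbutanoyl)oxy]-6-{[(3-methylbutanoyl)oxy]methyl}-2-[(4,4,5,5-tetramethyl-1,3,2-dioxaborolan-2-yl)methyl]dodeca-2,5,9-trienoate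
Product: 19 methyl (2Z,4R,5E,7R,9E)-7,12-dihydroxy-10-methyl-4-[(3-methylbutanoyl)oxy]-6-{[(3-methylbutanoyl)oxy]methyl}-2-[(4,4,5,5-tetramethyl-1,3,2-dioxaborolan-2-yl)methyl]dodeca-2,5,9-trienoate
Conditions: camphorsulfonic acid (10 mol%), MeOH–CH2Cl2, 0 °C
Reagents that add atoms: none
Why: Acid-catalysed methanolysis removes the unhindered primary silyl ether while the pinacol boronate, the esters and the secondary allylic alcohol are left intact.

Step 11
Reactants: 19 methyl (2Z,4R,5E,7R,9E)-7,12-dihydroxy-10-methyl-4-[(3-methylbutanoyl)oxy]-6-{[(3-methylbutanoyl)oxy]methyl}-2-[(4,4,5,5-tetramethyl-1,3,2-dioxaborolan-2-yl)methyl]dodeca-2,5,9-trienoate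
Product: 22 (3aR,4R,5E,7R,9E,11aS)-7-hydroxy-10-methyl-3-methylidene-6-{[(3-methylbutanoyl)oxy]methyl}-2-oxo-2,3,3a,4,7,8,11,11a-octahydrocyclodeca[b]furan-4-yl 3-methylbutanoate, via seco-aldehyde 20 (not isolated), via cyclised boron alkoxide 21 (not isolated)
Conditions: PhI(OAc)2, TEMPO (10 mol%), CH2Cl2, rt; then dilute to 1 mM, Sc(OTf)3 (10 mol%), 0 °C to rt; PPTS (cat.)
Reagents that add atoms: none
Why: Proposed new method: TEMPO/PhI(OAc)2 oxidises only the primary alcohol, and the aldehyde is then trapped intramolecularly by the 2-alkoxycarbonyl allylboronate through a Sc(OTf)3-accelerated chair-like six-membered transition state (C6 equatorial because it is trans to CH2B and the aldehyde chain equatorial, hence anti C7/C8 and a trans lactone; the C6 hydrogen eclipses the alkene to avoid allylic 1,3-strain with the cis ester, so the tether closes on the face that gives 7R,8S), after which the boron alkoxide lactonises onto the methyl ester so that the ten-membered ring and the α-methylene lactone form in one flask; the closest known reactions are the intermolecular Lewis-acid-catalysed allylboration–lactonisation of such boronates (Hall) and macrocyclic carbonyl allylations to germacrane rings with other allyl metals.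

## Compound list

1 | tert-butyl(but-3-yn-1-yloxy)dimethylsilane | C#CCCO[Si](C)(C)C(C)(C)C | starting material
2 | [(E)-4-(tert-butyldimethylsilyloxy)-2-methylbut-1-enyl]dimethylaluminium | C[Al](C)/C=C(\C)CCO[Si](C)(C)C(C)(C)C | intermediate
3 | lithium butyl[(E)-4-(tert-butyldimethylsilyloxy)-2-methylbut-1-enyl]dimethylaluminate | [Li+].CCCC[Al-](C)(C)/C=C(\C)CCO[Si](C)(C)C(C)(C)C | intermediate
4 | (E)-6-[(tert-butyldimethylsilyl)oxy]-4-methylhex-3-en-1-ol | OCC/C=C(\C)CCO[Si](C)(C)C(C)(C)C | intermediate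
5 | (E)-6-[(tert-butyldimethylsilyl)oxy]-4-methylhex-3-enal | O=CC/C=C(\C)CCO[Si](C)(C)C(C)(C)C | intermediate
6 | but-2-yne-1,4-diol | OCC#CCO | starting material
7 | 4-hydroxybut-2-yn-1-yl 3-methylbutanoate | CC(C)CC(=O)OCC#CCO | intermediate
8 | 4-oxobut-2-yn-1-yl 3-methylbutanoate | CC(C)CC(=O)OCC#CC=O | intermediate
9 | methyl propiolate | C#CC(=O)OC | starting material
10 | methylzinc acetylide of methyl propiolate | C[Zn]C#CC(=O)OC | intermediate
11 | methyl (R)-4-hydroxy-7-[(3-methylbutanoyl)oxy]hepta-2,5-diynoate | CC(C)CC(=O)OCC#C[C@@H](O)C#CC(=O)OC | intermediate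
12 | methyl (R)-4,7-bis[(3-methylbutanoyl)oxy]hepta-2,5-diynoate | CC(C)CC(=O)OCC#C[C@@H](OC(=O)CC(C)C)C#CC(=O)OC | intermediate
13 | methyl (2E,4S)-2-(diisobutylalumanyl)-4,7-bis[(3-methylbutanoyl)oxy]hept-2-en-5-ynoate | COC(=O)/C([Al](CC(C)C)CC(C)C)=C\[C@H](OC(=O)CC(C)C)C#CCOC(=O)CC(C)C | intermediate
14 | methyl (2Z,4S)-4,7-bis[(3-methylbutanoyl)oxy]-2-[(4,4,5,5-tetramethyl-1,3,2-dioxaborolan-2-yl)methyl]hept-2-en-5-ynoate | COC(=O)/C(CB1OC(C)(C)C(C)(C)O1)=C\[C@H](OC(=O)CC(C)C)C#CCOC(=O)CC(C)C | intermediate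
15 | methyl (2Z,4S,5E)-4,7-bis[(3-methylbutanoyl)oxy]-2-[(4,4,5,5-tetramethyl-1,3,2-dioxaborolan-2-yl)methyl]-6-(tributylstannyl)hepta-2,5-dienoate | CC(C)CC(=O)OC/C(=C\[C@@H](OC(=O)CC(C)C)/C=C(/CB1OC(C)(C)C(C)(C)O1)C(=O)OC)[Sn](CCCC)(CCCC)CCCC | intermediate
16 | methyl (2Z,4S,5E)-6-iodo-4,7-bis[(3-methylbutanoyl)oxy]-2-[(4,4,5,5-tetramethyl-1,3,2-dioxaborolan-2-yl)methyl]hepta-2,5-dienoate | CC(C)CC(=O)OC/C(I)=C\[C@@H](OC(=O)CC(C)C)/C=C(/CB1OC(C)(C)C(C)(C)O1)C(=O)OC | intermediate
17 | alkenylchromium dichloride from 16 (CrCl2 group in place of iodine, trivalent chromium) | CC(C)CC(=O)OC/C(=C\[C@@H](OC(=O)CC(C)C)/C=C(/CB1OC(C)(C)C(C)(C)O1)C(=O)OC)[Cr](Cl)Cl | intermediate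
18 | methyl (2Z,4R,5E,7R,9E)-12-[(tert-butyldimethylsilyl)oxy]-7-hydroxy-10-methyl-4-[(3-methylbutanoyl)oxy]-6-{[(3-methylbutanoyl)oxy]methyl}-2-[(4,4,5,5-tetramethyl-1,3,2-dioxaborolan-2-yl)methyl]dodeca-2,5,9-trienoate | CC(C)(C)[Si](C)(C)OCC/C(C)=C/C[C@@H](O)/C(COC(=O)CC(C)C)=C/[C@@H](OC(=O)CC(C)C)/C=C(/CB1OC(C)(C)C(C)(C)O1)C(=O)OC | intermediate
19 | methyl (2Z,4R,5E,7R,9E)-7,12-dihydroxy-10-methyl-4-[(3-methylbutanoyl)oxy]-6-{[(3-methylbutanoyl)oxy]methyl}-2-[(4,4,5,5-tetramethyl-1,3,2-dioxaborolan-2-yl)methyl]dodeca-2,5,9-trienoate | OCC/C(C)=C/C[C@@H](O)/C(COC(=O)CC(C)C)=C/[C@@H](OC(=O)CC(C)C)/C=C(/CB1OC(C)(C)C(C)(C)O1)C(=O)OC | intermediate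
20 | methyl (2Z,4R,5E,7R,9E)-7-hydroxy-10-methyl-4-[(3-methylbutanoyl)oxy]-6-{[(3-methylbutanoyl)oxy]methyl}-12-oxo-2-[(4,4,5,5-tetramethyl-1,3,2-dioxaborolan-2-yl)methyl]dodeca-2,5,9-trienoate | O=CC/C(C)=C/C[C@@H](O)/C(COC(=O)CC(C)C)=C/[C@@H](OC(=O)CC(C)C)/C=C(/CB1OC(C)(C)C(C)(C)O1)C(=O)OC | intermediate
21 | cyclised boron alkoxide: ten-membered carbocycle with C8–O–Bpin and the C7 2-(methoxycarbonyl)vinyl group, configured at C3, C6, C7, C8 as in 22 | C=C(C(=O)OC)[C@@H]1[C@@H](OB2OC(C)(C)C(C)(C)O2)C/C(C)=C/C[C@@H](O)/C(COC(=O)CC(C)C)=C/[C@H]1OC(=O)CC(C)C | intermediate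
22 | (3aR,4R,5E,7R,9E,11aS)-7-hydroxy-10-methyl-3-methylidene-6-{[(3-methylbutanoyl)oxy]methyl}-2-oxo-2,3,3a,4,7,8,11,11a-octahydrocyclodeca[b]furan-4-yl 3-methylbutanoate (CNP0317194.1) | C=C1C(=O)O[C@H]2C/C(C)=C/C[C@@H](O)/C(COC(=O)CC(C)C)=C/[C@@H](OC(=O)CC(C)C)[C@H]12 | target

## Step count and risks

Total: 11 steps. Longest linear sequence: 9 steps (steps 3 to 11); the aldehyde branch (steps 1 and 2) joins at step 9.

**Step 11 (ring closure) is the most likely to fail.** A boronic ester that reacts slowly even between two molecules is asked to close a ten-membered ring at high dilution, and the diastereoselectivity at C7/C8 rests on macrocyclic conformational control. The fallback sets out from 18 and comes back to the route at 22; it replaces the preformed boron nucleophile by an allylchromium made by reduction.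
- Perborate oxidation of the C–B bond of 18 (NaBO3·4H2O, THF/H2O) gives the primary allylic alcohol F1.
- Appel bromination (CBr4, PPh3, −20 °C), selective for the unhindered primary allylic hydroxyl over the C3 secondary one, gives the allylic bromide F2.
- HF·pyridine removes the silyl ether to give the bromo diol F3.
- TEMPO/PhI(OAc)2 gives the bromo aldehyde F4.
- CrCl2 in THF at high dilution closes both rings: divalent chromium reduces the bromide to the allylchromium, which adds to the aldehyde (intramolecular Nozaki–Hiyama allylation), and the chromium alkoxide lactonises to 22.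
- The weak point of this fallback is possible 1,4-elimination of the C6 ester from the allylchromium, which is why it is the second choice.

**Step 9 (C3 configuration).** The ligand-controlled addition may give a poor ratio at C3 on this hindered vinyl iodide. The fallback sets out from 5 and 16 and comes back at 18; it sets C3 by reduction instead of addition.
- The ligand-free NiCl2/CrCl2 coupling in DMSO gives the C3-epimeric alcohols F5.
- Dess–Martin oxidation gives the enone F6.
- Corey–Bakshi–Shibata reduction with the (S)-methyl oxazaborolidine and catecholborane at −78 °C gives 18; the branched alkenyl group acts as the large substituent, so the hydride is delivered to give the (R) carbinol.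

**Step 8 (vinyl iodide).** Tin may add with imperfect regiochemistry, and zerovalent palladium with tin hydride can cleave the allylic C6 ester or reduce the enoate. The fallback sets out from 14 and comes back at 16; it gives up the tin hydride/palladium chemistry for a silicon route.
- PtCl2/XPhos-catalysed cis-hydrosilylation with Et3SiH (THF, 50 °C) places silicon on the less hindered C4 and gives the alkenylsilane F7.
- Iododesilylation with N-iodosuccinimide in hexafluoroisopropanol at 0 °C gives 16 with retention of geometry.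

## Further compounds

F1 | step 11 | primary allylic alcohol: 18 with CH2OH in place of CH2Bpin | CC(C)(C)[Si](C)(C)OCC/C(C)=C/C[C@@H](O)/C(COC(=O)CC(C)C)=C/[C@@H](OC(=O)CC(C)C)/C=C(/CO)C(=O)OC
F2 | step 11 | allylic bromide: 18 with CH2Br in place of CH2Bpin | CC(C)(C)[Si](C)(C)OCC/C(C)=C/C[C@@H](O)/C(COC(=O)CC(C)C)=C/[C@@H](OC(=O)CC(C)C)/C=C(/CBr)C(=O)OC
F3 | step 11 | bromo diol: F2 without the silyl group | OCC/C(C)=C/C[C@@H](O)/C(COC(=O)CC(C)C)=C/[C@@H](OC(=O)CC(C)C)/C=C(/CBr)C(=O)OC
F4 | step 11 | bromo aldehyde: F3 with C8 oxidised to the aldehyde | O=CC/C(C)=C/C[C@@H](O)/C(COC(=O)CC(C)C)=C/[C@@H](OC(=O)CC(C)C)/C=C(/CBr)C(=O)OC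
F5 | step 9 | C3-epimeric mixture of 18 | CC(C)(C)[Si](C)(C)OCC/C(C)=C/CC(O)/C(COC(=O)CC(C)C)=C/[C@@H](OC(=O)CC(C)C)/C=C(/CB1OC(C)(C)C(C)(C)O1)C(=O)OC
F6 | step 9 | enone: 18 with the C3 carbinol oxidised to the ketone | CC(C)(C)[Si](C)(C)OCC/C(C)=C/CC(=O)/C(COC(=O)CC(C)C)=C/[C@@H](OC(=O)CC(C)C)/C=C(/CB1OC(C)(C)C(C)(C)O1)C(=O)OC
F7 | step 8 | alkenylsilane: 16 with SiEt3 in place of iodine | CC(C)CC(=O)OC/C(=C\[C@@H](OC(=O)CC(C)C)/C=C(/CB1OC(C)(C)C(C)(C)O1)C(=O)OC)[Si](CC)(CC)CC
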